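**Plan**

1. Retrosynthesis: C4–OH goes back to C4=O (hydride) and C3–OH to C3–H (enol oxidation). The C2–C3 bond is then cut to an α-diazoketone whose carbenoid carbon (C3) faces the O–CH2–aryl group on O1. The two O–CH2Ar bonds, the C4–C4a bond (Hoesch) and two ring C–O bonds lead back to 2,6-dimethoxyphenol.
2. Forward: pentaoxygenated A ring (steps 1–4), B ring attached as a benzylic ether on O1 (step 6), diazoketone (step 7), pyranone ring closed by C–H insertion (step 8), C3–OH (step 9), debenzylation (step 10), C4–OH (step 11).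
3. Enabling feature: the C2–H bond is benzylic to the 3,4,5-trioxygenated B ring and α to the ether oxygen O1, and the O1–C8a–C4a–C4 edge of the A ring holds it in a six-membered array with C3. Both oxygens ortho to the acyl group carry the same benzylic group, so the two insertion sites are equivalent; the spare group is hydrogenolysed off the C5 oxygen at the end.
4. Stereochemistry: C2 from the chiral dirhodium carboxylate (catalyst control); C3 from epoxidation of the Δ3 enol ether anti to the 2-aryl group; C4 from axial hydride addition (3,4-trans).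

Key step: step 8

Remark: the sense of induction of the dirhodium catalyst cannot be predicted with certainty for this substrate; the catalyst enantiomer that delivers the 2S flavanone is the one to be used.
Remark: [3,4,5-tris(benzyloxy)phenyl]methanol (8) is taken as a purchased building block.

**Route**

Step 1
Reactants: 1 2,6-dimethoxyphenol
Product: 3 2-(benzyloxy)-1,3-dimethoxybenzene
Conditions: BnBr, K2CO3, DMF, rt
Reagents that add atoms: benzyl bromide, BrCc1ccccc1
Why: Williamson etherification of the phenoxide masks the future C7–OH as a benzyl ether that is removed with all the others in step 10.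

Step 2
Reactants: 3 2-(benzyloxy)-1,3-dimethoxybenzene
Product: 4 3-(benzyloxy)-1,5-dibromo-2,4-dimethoxybenzene
Conditions: NBS (2.1 equiv), MeCN, 0 °C → rt, dark
Reagents that add atoms: N-bromosuccinimide, O=C1CCC(=O)N1Br
Why: Electrophilic aromatic bromination should go twice to the positions that are ortho to one methoxy group and para to the other (as with 1,2,3-trimethoxybenzene), because the flanked central benzyloxy group is twisted out of conjugation and activates its para position least.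

Step 3
Reactants: 4 3-(benzyloxy)-1,5-dibromo-2,4-dimethoxybenzene
Product: 5 5-(benzyloxy)-4,6-dimethoxybenzene-1,3-diol
Conditions: Pd2(dba)3 (cat.), tBuXPhos (cat.), KOH, 1,4-dioxane/H2O, 100 °C, Ar; then aq HCl
Reagents that add atoms: potassium hydroxide, [K+].[OH-]
Why: Palladium-catalysed C–O coupling of aryl bromides with hydroxide (Buchwald-type hydroxylation) should convert both C–Br bonds into the phenols that become O1 and the C5 oxygen, leaving the benzyl ether untouched.

Step 4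
Reactants: 5 5-(benzyloxy)-4,6-dimethoxybenzene-1,3-diol
Product: 7 1-[4-(benzyloxy)-2,6-dihydroxy-3,5-dimethoxyphenyl]ethan-1-one, via ketiminium chloride 6 (not isolated)
Conditions: MeCN, ZnCl2, HCl (g), Et2O, 0 °C; then H2O, 90 °C
Reagents that add atoms: acetonitrile, CC#N; water, O; hydrogen chloride, Cl (counter-ion of 6 only)
Why: Houben–Hoesch acylation, in which the only unsubstituted ring carbon (between the two hydroxyl groups of a pentaoxygenated ring) should attack the nitrilium ion and hydrolysis of the ketiminium salt gives the methyl ketone that supplies C4 and C3.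

Step 5
Reactants: 8 [3,4,5-tris(benzyloxy)phenyl]methanol
Product: 9 1,2,3-tris(benzyloxy)-5-(chloromethyl)benzene
Conditions: SOCl2, DMF (cat.), CH2Cl2, 0 °C → rt
Reagents that add atoms: thionyl chloride, ClS(Cl)=O
Why: Chlorination of the benzylic alcohol through its chlorosulfite gives the alkylating agent that carries the B ring and the future C2.

Step 6
Reactants: 7 1-[4-(benzyloxy)-2,6-dihydroxy-3,5-dimethoxyphenyl]ethan-1-one; 9 1,2,3-tris(benzyloxy)-5-(chloromethyl)benzene (2.2 equiv)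
Product: 10 1-[4-(benzyloxy)-3,5-dimethoxy-2,6-bis({[3,4,5-tris(benzyloxy)phenyl]methoxy})phenyl]ethan-1-one
Conditions: K2CO3, KI (cat.), DMF, 70 °C
Reagents that add atoms: none
Why: Double Williamson etherification of both ortho phenols gives a mirror-symmetric ketone in which either benzylic ether can serve as O1–C2 and the other is a hydrogenolysable protecting group for the C5 oxygen.

Step 7
Reactants: 10 1-[4-(benzyloxy)-3,5-dimethoxy-2,6-bis({[3,4,5-tris(benzyloxy)phenyl]methoxy})phenyl]ethan-1-one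
Product: 12 1-[4-(benzyloxy)-3,5-dimethoxy-2,6-bis({[3,4,5-tris(benzyloxy)phenyl]methoxy})phenyl]-2-diazoethan-1-one, via trifluoroacetyl diketone 11 (not isolated)
Conditions: LiHMDS, THF, −78 °C; CF3CO2CH2CF3; aq HCl quench; then MsN3, Et3N, H2O (1 equiv), MeCN, rt
Reagents that add atoms: methanesulfonyl azide, CS(=O)(=O)N=[N+]=[N-]; 2,2,2-trifluoroethyl trifluoroacetate, O=C(OCC(F)(F)F)C(F)(F)F (its CF3CO group is carried by 11 only)
Why: Danheiser detrifluoroacetylative diazo transfer, in which Claisen trifluoroacetylation of the methyl ketone enolate activates the CH2 for Regitz diazo transfer and retro-Claisen loss of the trifluoroacetyl group leaves the diazomethyl ketone.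

Step 8
Reactants: 12 1-[4-(benzyloxy)-3,5-dimethoxy-2,6-bis({[3,4,5-tris(benzyloxy)phenyl]methoxy})phenyl]-2-diazoethan-1-one
Product: 13 (2S)-7-(benzyloxy)-6,8-dimethoxy-2-[3,4,5-tris(benzyloxy)phenyl]-5-{[3,4,5-tris(benzyloxy)phenyl]methoxy}-2,3-dihydro-4H-chromen-4-one
Conditions: Rh2(PTTL)4 (1 mol %) of the hand that delivers (2S)-13, CH2Cl2, 4 Å MS, −20 °C → rt, slow addition of 12
Reagents that add atoms: none
Why: Loss of N2 from 12 at the dirhodium core gives an electrophilic rhodium carbenoid at the future C3, which takes the C2–H bond of an O–CH2Ar group in a concerted, asynchronous, hydride-transfer-like three-centre insertion and so forms the C2–C3 bond; the closest known reaction is the Rh(II)-carboxylate-catalysed C–H insertion of 2-alkoxyaryl α-diazoketones to chroman-4-ones, including its enantioselective form with chiral carboxylates. The pyranone ring closes as a 1,6-C–H insertion through a six-membered cyclic transition state made of C3, C4, C4a, C8a, O1 and C2. The only new stereocentre, C2, should be set by the chiral carboxylate ligand wall, which selects one of the enantiotopic benzylic hydrogens of the mirror-symmetric substrate. The step needs C–H insertion to outrun oxonium-ylide formation with [1,2]-benzyl shift, Wolff rearrangement and carbene dimerisation: the C–H bond is doubly activated (α to O1 and benzylic to a trioxygenated ring), the aryl-ether oxygen flanked by two ortho substituents is a poor ylide donor, the carboxylate catalyst at low temperature disfavours Wolff chemistry and slow addition disfavours dimerisation. Site selectivity is secured by symmetry, since both ortho oxygens carry the same 3,4,5-tris(benzyloxy)benzyl group and either insertion gives 13, while the 7-O-benzyl and methoxy C–H bonds are out of reach of the carbenoid.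

Step 9
Reactants: 13 (2S)-7-(benzyloxy)-6,8-dimethoxy-2-[3,4,5-tris(benzyloxy)phenyl]-5-{[3,4,5-tris(benzyloxy)phenyl]methoxy}-2,3-dihydro-4H-chromen-4-one
Product: 16 (2R,3R)-7-(benzyloxy)-3-hydroxy-6,8-dimethoxy-2-[3,4,5-tris(benzyloxy)phenyl]-5-{[3,4,5-tris(benzyloxy)phenyl]methoxy}-2,3-dihydro-4H-chromen-4-one, via trimethylsilyl enol ether 14 (not isolated), via silyloxy epoxide 15 (not isolated)
Conditions: TMSOTf, Et3N, CH2Cl2, 0 °C; then DMDO, acetone/CH2Cl2, −40 → 0 °C; then aq citric acid, MeOH, 0 °C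
Reagents that add atoms: dimethyldioxirane, CC1(C)OO1; trimethylsilyl trifluoromethanesulfonate, C[Si](C)(C)OS(=O)(=O)C(F)(F)F (its SiMe3 group is carried by 14 and 15 only)
Why: Rubottom oxidation, in which soft enolisation should give the Δ3 silyl enol ether without opening the pyranone, the dioxirane should epoxidise the face anti to the 2-aryl group, and acid collapse of the silyloxy epoxide gives the 3-hydroxy ketone with OH trans to the aryl group (also the more stable epimer).

Step 10
Reactants: 16 (2R,3R)-7-(benzyloxy)-3-hydroxy-6,8-dimethoxy-2-[3,4,5-tris(benzyloxy)phenyl]-5-{[3,4,5-tris(benzyloxy)phenyl]methoxy}-2,3-dihydro-4H-chromen-4-one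
Product: 17 (2R,3R)-3,5,7-trihydroxy-6,8-dimethoxy-2-(3,4,5-trihydroxyphenyl)-2,3-dihydro-4H-chromen-4-one
Conditions: H2 (1 atm), 10% Pd/C, EtOAc/MeOH, rt
Reagents that add atoms: none
Why: Neutral hydrogenolysis should cleave the seven benzyl ethers and the benzylic ether on the C5 oxygen while the aryl ketone and the O1–C2 bond survive, as in the debenzylation of benzylated dihydroflavonols; it is placed before the reduction so that no benzylic C4–OH is exposed to Pd/H2.

Step 11
Reactants: 17 (2R,3R)-3,5,7-trihydroxy-6,8-dimethoxy-2-(3,4,5-trihydroxyphenyl)-2,3-dihydro-4H-chromen-4-one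
Product: 18 (2R,3S,4R)-6,8-dimethoxy-2-(3,4,5-trihydroxyphenyl)-3,4-dihydro-2H-chromene-3,4,5,7-tetrol
Conditions: NaBH4, degassed EtOH, 0 °C → rt, Ar; AcOH to pH 6
Reagents that add atoms: none
Why: Borohydride reduction of a 2,3-trans-dihydroflavonol, in which axial hydride delivery to C4 of the half-chair with equatorial 2-aryl and 3-OH groups should give the equatorial 4-OH, that is the 3,4-trans (4R) diol, as known for the reduction of dihydroquercetin-type ketones.

**Compound list**

1 | 2,6-dimethoxyphenol | COc1cccc(OC)c1O | starting material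
3 | 2-(benzyloxy)-1,3-dimethoxybenzene | COc1cccc(OC)c1OCc1ccccc1 | intermediate
4 | 3-(benzyloxy)-1,5-dibromo-2,4-dimethoxybenzene | COc1c(Br)cc(Br)c(OC)c1OCc1ccccc1 | intermediate
5 | 5-(benzyloxy)-4,6-dimethoxybenzene-1,3-diol | COc1c(O)cc(O)c(OC)c1OCc1ccccc1 | intermediate
6 | 1-[4-(benzyloxy)-2,6-dihydroxy-3,5-dimethoxyphenyl]ethan-1-iminium chloride | CC(=[NH2+])c1c(O)c(OC)c(OCc2ccccc2)c(OC)c1O.[Cl-] | intermediate
7 | 1-[4-(benzyloxy)-2,6-dihydroxy-3,5-dimethoxyphenyl]ethan-1-one | CC(=O)c1c(O)c(OC)c(OCc2ccccc2)c(OC)c1O | intermediate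
8 | [3,4,5-tris(benzyloxy)phenyl]methanol | OCc1cc(OCc2ccccc2)c(OCc2ccccc2)c(OCc2ccccc2)c1 | starting material
9 | 1,2,3-tris(benzyloxy)-5-(chloromethyl)benzene | ClCc1cc(OCc2ccccc2)c(OCc2ccccc2)c(OCc2ccccc2)c1 | intermediate
10 | 1-[4-(benzyloxy)-3,5-dimethoxy-2,6-bis({[3,4,5-tris(benzyloxy)phenyl]methoxy})phenyl]ethan-1-one | CC(=O)c1c(OCc2cc(OCc3ccccc3)c(OCc3ccccc3)c(OCc3ccccc3)c2)c(OC)c(OCc2ccccc2)c(OC)c1OCc1cc(OCc2ccccc2)c(OCc2ccccc2)c(OCc2ccccc2)c1 | intermediate
11 | 1-[4-(benzyloxy)-3,5-dimethoxy-2,6-bis({[3,4,5-tris(benzyloxy)phenyl]methoxy})phenyl]-4,4,4-trifluorobutane-1,3-dione | O=C(CC(=O)C(F)(F)F)c1c(OCc2cc(OCc3ccccc3)c(OCc3ccccc3)c(OCc3ccccc3)c2)c(OC)c(OCc2ccccc2)c(OC)c1OCc1cc(OCc2ccccc2)c(OCc2ccccc2)c(OCc2ccccc2)c1 | intermediate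
12 | 1-[4-(benzyloxy)-3,5-dimethoxy-2,6-bis({[3,4,5-tris(benzyloxy)phenyl]methoxy})phenyl]-2-diazoethan-1-one | [N-]=[N+]=CC(=O)c1c(OCc2cc(OCc3ccccc3)c(OCc3ccccc3)c(OCc3ccccc3)c2)c(OC)c(OCc2ccccc2)c(OC)c1OCc1cc(OCc2ccccc2)c(OCc2ccccc2)c(OCc2ccccc2)c1 | intermediate
13 | (2S)-7-(benzyloxy)-6,8-dimethoxy-2-[3,4,5-tris(benzyloxy)phenyl]-5-{[3,4,5-tris(benzyloxy)phenyl]methoxy}-2,3-dihydro-4H-chromen-4-one | COc1c(OCc3ccccc3)c(OC)c2c(c1OCc1cc(OCc3ccccc3)c(OCc3ccccc3)c(OCc3ccccc3)c1)C(=O)C[C@@H](c1cc(OCc3ccccc3)c(OCc3ccccc3)c(OCc3ccccc3)c1)O2 | intermediate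
14 | (2S)-7-(benzyloxy)-6,8-dimethoxy-2-[3,4,5-tris(benzyloxy)phenyl]-5-{[3,4,5-tris(benzyloxy)phenyl]methoxy}-4-[(trimethylsilyl)oxy]-2H-chromene | COc1c(OCc3ccccc3)c(OC)c2c(c1OCc1cc(OCc3ccccc3)c(OCc3ccccc3)c(OCc3ccccc3)c1)C(O[Si](C)(C)C)=C[C@@H](c1cc(OCc3ccccc3)c(OCc3ccccc3)c(OCc3ccccc3)c1)O2 | intermediate
15 | 3,4-epoxide of 14, oxirane oxygen trans to the 2-aryl group (2R,3R,4R in flavan numbering), 4-[(trimethylsilyl)oxy] retained | COc1c(OCc3ccccc3)c(OC)c2c(c1OCc1cc(OCc3ccccc3)c(OCc3ccccc3)c(OCc3ccccc3)c1)[C@]4(O[Si](C)(C)C)O[C@@H]4[C@@H](c1cc(OCc3ccccc3)c(OCc3ccccc3)c(OCc3ccccc3)c1)O2 | intermediate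
16 | (2R,3R)-7-(benzyloxy)-3-hydroxy-6,8-dimethoxy-2-[3,4,5-tris(benzyloxy)phenyl]-5-{[3,4,5-tris(benzyloxy)phenyl]methoxy}-2,3-dihydro-4H-chromen-4-one | COc1c(OCc3ccccc3)c(OC)c2c(c1OCc1cc(OCc3ccccc3)c(OCc3ccccc3)c(OCc3ccccc3)c1)C(=O)[C@H](O)[C@@H](c1cc(OCc3ccccc3)c(OCc3ccccc3)c(OCc3ccccc3)c1)O2 | intermediate
17 | (2R,3R)-3,5,7-trihydroxy-6,8-dimethoxy-2-(3,4,5-trihydroxyphenyl)-2,3-dihydro-4H-chromen-4-one | COc1c(O)c(OC)c2c(c1O)C(=O)[C@H](O)[C@@H](c1cc(O)c(O)c(O)c1)O2 | intermediate
18 | (2R,3S,4R)-6,8-dimethoxy-2-(3,4,5-trihydroxyphenyl)-3,4-dihydro-2H-chromene-3,4,5,7-tetrol | COc1c(O)c(OC)c2c(c1O)[C@@H](O)[C@H](O)[C@@H](c1cc(O)c(O)c(O)c1)O2 | target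

Total step count: 11.
Longest linear sequence: 10 steps (steps 1–4 and 6–11, from 1); step 5 is a one-step side branch.

**Steps most likely to fail**

Step 8. The carbenoid may be captured by the ether oxygen (oxonium ylide, then [1,2]-benzyl shift) instead of inserting, or the insertion may run with low enantioselectivity. The fallback forms the C2–aryl bond instead of the C2–C3 bond. It sets out from 7 and comes back at 13. Mono-alkylation of 7 with one equivalent of 9 (K2CO3, acetone, reflux) should stop at the hydrogen-bonded 1-[4-(benzyloxy)-2-hydroxy-3,5-dimethoxy-6-{[3,4,5-tris(benzyloxy)phenyl]methoxy}phenyl]ethan-1-one F1. Condensation with N,N-dimethylformamide dimethyl acetal (toluene, 100 °C) gives the (2E)-3-(dimethylamino)prop-2-en-1-one (enaminone) F2. Brief treatment with acid (aq HCl, CH2Cl2) closes it to 7-(benzyloxy)-6,8-dimethoxy-5-{[3,4,5-tris(benzyloxy)phenyl]methoxy}-4H-chromen-4-one F3. Palladium-catalysed asymmetric conjugate addition of purchased 3,4,5-tris(benzyloxy)phenylboronic acid (Pd(OCOCF3)2, t-BuPyOx of the antipode that gives 2S, NH4PF6, H2O, ClCH2CH2Cl, 60 °C) then gives 13.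

Step 9. Enolisation may trigger β-elimination of the aryloxide (opening of the pyranone to the chalcone), and the epoxidation may show poor facial selectivity or over-oxidise the electron-rich rings. The fallback installs the C3 oxygen before the ring is closed. It sets out from 7 and comes back at 17. Protection of both phenols (MOMCl, iPr2NEt, CH2Cl2) gives 1-[4-(benzyloxy)-3,5-dimethoxy-2,6-bis(methoxymethoxy)phenyl]ethan-1-one F4. Claisen–Schmidt condensation with 3,4,5-tris(benzyloxy)benzaldehyde (KOH, EtOH/THF) gives the (2E)-chalcone F5. Juliá–Colonna epoxidation (poly-L-leucine or its antipode, whichever gives the 2R,3S oxirane, urea–H2O2, DBU, THF) gives the trans-(2R,3S)-epoxy ketone F6. HCl in MeOH/THF removes the MOM groups, and the freed phenol opens the oxirane at the benzylic carbon; the retained C3 configuration fixes the absolute sense and the ring closes trans to give (2R,3R)-7-(benzyloxy)-3,5-dihydroxy-6,8-dimethoxy-2-[3,4,5-tris(benzyloxy)phenyl]-2,3-dihydro-4H-chromen-4-one F7. Hydrogenolysis (H2, Pd/C) then gives 17.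

Step 3. The second C–O coupling may stall, protodebromination may compete, and the electron-rich resorcinol may decompose oxidatively in hot base. The fallback makes the C–O bonds by boron-to-oxygen migration instead of reductive elimination. It sets out from 4 and comes back at 5. Miyaura borylation (B2pin2, Pd(dppf)Cl2, KOAc, 1,4-dioxane, 90 °C) gives 2,2'-[5-(benzyloxy)-4,6-dimethoxy-1,3-phenylene]bis(4,4,5,5-tetramethyl-1,3,2-dioxaborolane) F8. Oxidation (H2O2, NaOH, THF/H2O, 0 °C) under mild, cold conditions gives 5.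

**Further compounds**

F1 | step 8 | 1-[4-(benzyloxy)-2-hydroxy-3,5-dimethoxy-6-{[3,4,5-tris(benzyloxy)phenyl]methoxy}phenyl]ethan-1-one | CC(=O)c1c(O)c(OC)c(OCc2ccccc2)c(OC)c1OCc1cc(OCc2ccccc2)c(OCc2ccccc2)c(OCc2ccccc2)c1
F2 | step 8 | (2E)-1-[4-(benzyloxy)-2-hydroxy-3,5-dimethoxy-6-{[3,4,5-tris(benzyloxy)phenyl]methoxy}phenyl]-3-(dimethylamino)prop-2-en-1-one | CN(C)/C=C/C(=O)c1c(O)c(OC)c(OCc2ccccc2)c(OC)c1OCc1cc(OCc2ccccc2)c(OCc2ccccc2)c(OCc2ccccc2)c1
F3 | step 8 | 7-(benzyloxy)-6,8-dimethoxy-5-{[3,4,5-tris(benzyloxy)phenyl]methoxy}-4H-chromen-4-one | COc1c(OCc3ccccc3)c(OC)c2occc(=O)c2c1OCc1cc(OCc3ccccc3)c(OCc3ccccc3)c(OCc3ccccc3)c1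
F4 | step 9 | 1-[4-(benzyloxy)-3,5-dimethoxy-2,6-bis(methoxymethoxy)phenyl]ethan-1-one | CC(=O)c1c(OCOC)c(OC)c(OCc2ccccc2)c(OC)c1OCOC
F5 | step 9 | (2E)-1-[4-(benzyloxy)-3,5-dimethoxy-2,6-bis(methoxymethoxy)phenyl]-3-[3,4,5-tris(benzyloxy)phenyl]prop-2-en-1-one | O=C(/C=C/c1cc(OCc2ccccc2)c(OCc2ccccc2)c(OCc2ccccc2)c1)c1c(OCOC)c(OC)c(OCc2ccccc2)c(OC)c1OCOC
F6 | step 9 | [4-(benzyloxy)-3,5-dimethoxy-2,6-bis(methoxymethoxy)phenyl]{(2R,3S)-3-[3,4,5-tris(benzyloxy)phenyl]oxiran-2-yl}methanone | O=C([C@@H]1O[C@H]1c1cc(OCc2ccccc2)c(OCc2ccccc2)c(OCc2ccccc2)c1)c1c(OCOC)c(OC)c(OCc2ccccc2)c(OC)c1OCOC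
F7 | step 9 | (2R,3R)-7-(benzyloxy)-3,5-dihydroxy-6,8-dimethoxy-2-[3,4,5-tris(benzyloxy)phenyl]-2,3-dihydro-4H-chromen-4-one | COc1c(OCc3ccccc3)c(OC)c2c(c1O)C(=O)[C@H](O)[C@@H](c1cc(OCc3ccccc3)c(OCc3ccccc3)c(OCc3ccccc3)c1)O2
F8 | step 3 | 2,2'-[5-(benzyloxy)-4,6-dimethoxy-1,3-phenylene]bis(4,4,5,5-tetramethyl-1,3,2-dioxaborolane) | COc1c(B2OC(C)(C)C(C)(C)O2)cc(B2OC(C)(C)C(C)(C)O2)c(OC)c1OCc1ccccc1
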